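**Retrosynthetic overview**

- The flavonol pyranone is disconnected last: 3-hydroxylation ⇐ flavone 23 ⇐ chalcone 22 ⇐ aldehyde 19 + acetophenone 21. The formyl group at C4 comes from aryl bromide 17.
- The route rests on C3 of the dihydrobenzofuran, which carries aromatic C3a and the one-carbon CH2OH group. That pattern is what remains when C4 of a chroman-4-one leaves the ring as an ester and its bond to C4a is handed over to C3.
- Ester 14 is therefore traced to (R)-flavanone 12 by oxidative ring contraction, 12 to chromone 8 plus arylboronic acid 11 by asymmetric conjugate addition, and 8 to 2,3-dihydroxybenzaldehyde 1.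
- Rings form in this order: pyranone of chromone 8 (step 6), its contraction to the dihydrofuran ring (step 10), pyranone of the flavonol (step 17).

Key step: step 10

Assumption: the (R)-configured bisphosphine in step 9 is taken to give the (2R)-flavanone, by analogy with the usual facial sense of rhodium/biaryl-bisphosphine conjugate additions; if the first run shows the opposite sense, the (S)-ligand is used and nothing else changes.

**Route**

Step 1
Reactants: 1 2,3-dihydroxybenzaldehyde
Product: 2 3-(benzyloxy)-2-hydroxybenzaldehyde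
Conditions: NaH (2.2 equiv), DMSO/THF, rt; BnBr (1.0 equiv), rt; then dilute HCl
Reagents that add atoms: benzyl bromide, BrCc1ccccc1
Why: Williamson etherification of the dianion, in which the 2-phenoxide is held by conjugation and chelation with the formyl group, so the 3-phenoxide is the more nucleophilic site and takes the single equivalent of benzyl bromide.

Step 2
Reactants: 2 3-(benzyloxy)-2-hydroxybenzaldehyde
Product: 3 2-(benzyloxy)-6-formylphenyl acetate
Conditions: Ac2O, pyridine, DMAP (cat.), CH2Cl2, rt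
Reagents that add atoms: acetic anhydride, CC(=O)OC(C)=O
Why: Phenol acylation, which turns the 2-oxygen into a weak donor so that it no longer directs the bromination of step 3.

Step 3
Reactants: 3 2-(benzyloxy)-6-formylphenyl acetate
Product: 4 6-(benzyloxy)-3-bromo-2-formylphenyl acetate
Conditions: Br2 (1.05 equiv), NaOAc, AcOH, rt
Reagents that add atoms: bromine, BrBr
Why: Electrophilic aromatic bromination, directed by the benzyloxy group (the only strong donor left) to its para position next to the formyl group, as is known for the 3-methoxy analogue.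

Step 4
Reactants: 4 6-(benzyloxy)-3-bromo-2-formylphenyl acetate
Product: 5 6-(benzyloxy)-3-bromo-2-(1-hydroxyethyl)phenol (racemic carbinol)
Conditions: MeMgBr (3.5 equiv), THF, 0 °C to rt; then H2O
Reagents that add atoms: methylmagnesium bromide, C[Mg]Br
Why: Grignard addition to the aldehyde, in which the excess reagent also cleaves the aryl acetate and frees the phenol in the same operation; the carbinol centre is formed racemic and is removed in step 5.

Step 5
Reactants: 5 6-(benzyloxy)-3-bromo-2-(1-hydroxyethyl)phenol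
Product: 6 1-[3-(benzyloxy)-6-bromo-2-hydroxyphenyl]ethan-1-one
Conditions: MnO2 (activated, excess), CH2Cl2, rt
Reagents that add atoms: none
Why: Heterogeneous MnO2 oxidation of a benzylic alcohol, which tolerates the free phenol and gives the hydrogen-bonded ortho-hydroxy ketone.

Step 6
Reactants: 6 1-[3-(benzyloxy)-6-bromo-2-hydroxyphenyl]ethan-1-one
Product: 8 8-(benzyloxy)-5-bromo-4H-chromen-4-one, via enaminone 7 (not isolated)
Conditions: Me2NCH(OMe)2, toluene, 100 °C; then conc. HCl, CH2Cl2, 40 °C
Reagents that add atoms: N,N-dimethylformamide dimethyl acetal, COC(OC)N(C)C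
Why: Standard enaminone route to chromones: condensation of the methyl ketone with the amide acetal, then acid-promoted addition of the phenol to the β-carbon and loss of dimethylamine.

Step 7
Reactants: 9 2-methoxy-4-(4,4,5,5-tetramethyl-1,3,2-dioxaborolan-2-yl)phenol
Product: 10 2-methoxy-4-(4,4,5,5-tetramethyl-1,3,2-dioxaborolan-2-yl)phenyl methanesulfonate
Conditions: MsCl, Et3N, CH2Cl2, 0 °C
Reagents that add atoms: methanesulfonyl chloride, CS(=O)(=O)Cl
Why: Sulfonylation of the phenol, to which the pinacol boronate is inert; the mesylate is the electron-withdrawing mask needed in step 10.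

Step 8
Reactants: 10 2-methoxy-4-(4,4,5,5-tetramethyl-1,3,2-dioxaborolan-2-yl)phenyl methanesulfonate
Product: 11 [3-methoxy-4-(methylsulfonyloxy)phenyl]boronic acid
Conditions: NaIO4, NH4OAc, acetone/H2O, rt
Reagents that add atoms: water, O
Why: Hydrolysis of the boronic ester, driven by periodate cleavage of the released pinacol (Malaprade glycol cleavage) under near-neutral conditions that leave the aryl mesylate intact.

Step 9
Reactants: 8 8-(benzyloxy)-5-bromo-4H-chromen-4-one; 11 [3-methoxy-4-(methylsulfonyloxy)phenyl]boronic acid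
Product: 12 (2R)-8-(benzyloxy)-5-bromo-2-[3-methoxy-4-(methylsulfonyloxy)phenyl]-2,3-dihydro-4H-chromen-4-one
Conditions: [Rh(OH)(cod)]2 (1.5 mol%), (R)-MeO-F12-BIPHEP [(R)-6,6'-dimethoxy-2,2'-bis{bis(3,4,5-trifluorophenyl)phosphino}biphenyl] (3.3 mol%), 11 (3 equiv), toluene/H2O, 50 °C
Reagents that add atoms: none
Why: Hayashi–Miyaura conjugate addition, in which the aryl group passes from boron to a hydroxorhodium–bisphosphine complex, the C2=C3 bond inserts on the face chosen by the ligand (catalyst control sets C2 as R) and water releases the flavanone, while the electron-poor ligand allows base-free conditions so the product is not ring-opened to the chalcone.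

Step 10
Reactants: 12 (2R)-8-(benzyloxy)-5-bromo-2-[3-methoxy-4-(methylsulfonyloxy)phenyl]-2,3-dihydro-4H-chromen-4-one
Product: 14 methyl (2R,3R)-7-(benzyloxy)-4-bromo-2-[3-methoxy-4-(methylsulfonyloxy)phenyl]-2,3-dihydro-1-benzofuran-3-carboxylate (2,3-trans), via enol ether 13 (not isolated)
Conditions: PhI(OAc)2 (1.3 equiv), conc. H2SO4 (1.5 equiv), HC(OMe)3, 0 °C to rt; then aq. NaHCO3
Reagents that add atoms: trimethyl orthoformate, COC(OC)OC; water, O
Why: Acid and trimethyl orthoformate convert ketone 12 into its dimethyl ketal and enol ether 13, PhI(OAc)2 attacks C3 of 13 anti to the C2 aryl group and methanol restores the ketal at C4, after which the fused aryl carbon C4a shifts from C4 to C3 as iodobenzene leaves and the resulting dimethoxycarbenium ion is taken up as the ortho ester and hydrolysed to the methyl ester on work-up. This is the known oxidative ring contraction of flavanones by trivalent iodine (or trivalent thallium) in trimethyl orthoformate, a member of the oxidative 1,2-aryl shift family that turns aryl ketones into arylalkanoates. The dihydrofuran ring is closed by the 1,2-shift itself, which forms C3–C3a and contracts the six-membered pyranone to the five-membered ring, and not by cyclisation of an open chain. C2 is carried over unchanged from 12 and controls the new C3 centre: the iodane enters trans to the aryl group and the shift inverts C3, which places the ester trans to the aryl group, the more stable arrangement as well. The step needs migration of ring A in preference to the C2 aryl group (which would lead to an isoflavone) and no dehydrogenation to the flavone; the mesylate makes the C2 aryl group electron-poor and also keeps the benzylic C2–O bond from ionising in acid, while C4a has the ring oxygen in its ortho position to stabilise the bridged transition state.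

Step 11
Reactants: 14 methyl (2R,3R)-7-(benzyloxy)-4-bromo-2-[3-methoxy-4-(methylsulfonyloxy)phenyl]-2,3-dihydro-1-benzofuran-3-carboxylate
Product: 15 4-[(2R,3S)-7-(benzyloxy)-4-bromo-3-(hydroxymethyl)-2,3-dihydro-1-benzofuran-2-yl]-2-methoxyphenyl methanesulfonate
Conditions: i-Bu2AlH (DIBAL-H, 2.5 equiv), CH2Cl2, −78 to 0 °C; then aq. potassium sodium tartrate
Reagents that add atoms: none
Why: Hydride reduction of the ester under non-basic conditions, done first so that the β-aryloxy ester never meets base (no epimerisation or E1cB ring opening); aryl mesylate and aryl bromide are inert at low temperature, and C3 keeps its arrangement (the descriptor becomes S only through the priority rules).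

Step 12
Reactants: 15 4-[(2R,3S)-7-(benzyloxy)-4-bromo-3-(hydroxymethyl)-2,3-dihydro-1-benzofuran-2-yl]-2-methoxyphenyl methanesulfonate
Product: 16 4-[(2R,3S)-7-(benzyloxy)-4-bromo-3-(hydroxymethyl)-2,3-dihydro-1-benzofuran-2-yl]-2-methoxyphenol
Conditions: KOH (3 M aq.), MeOH/THF, 60 °C; then dilute HCl to pH 5
Reagents that add atoms: none
Why: Alkaline hydrolysis of the aryl sulfonate by attack at sulfur, which is safe now that the ester is gone and no base-labile group remains.

Step 13
Reactants: 16 4-[(2R,3S)-7-(benzyloxy)-4-bromo-3-(hydroxymethyl)-2,3-dihydro-1-benzofuran-2-yl]-2-methoxyphenol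
Product: 17 (2R,3S)-7-(benzyloxy)-2-[4-(benzyloxy)-3-methoxyphenyl]-3-[(benzyloxy)methyl]-4-bromo-2,3-dihydro-1-benzofuran
Conditions: NaH (2.5 equiv), BnBr (2.4 equiv), n-Bu4NI (cat.), DMF, 0 °C to rt
Reagents that add atoms: benzyl bromide, BrCc1ccccc1
Why: Double Williamson etherification of the phenol and the primary alcohol, which puts every hydroxyl under the same protecting group for one final deprotection.

Step 14
Reactants: 17 (2R,3S)-7-(benzyloxy)-2-[4-(benzyloxy)-3-methoxyphenyl]-3-[(benzyloxy)methyl]-4-bromo-2,3-dihydro-1-benzofuran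
Product: 19 (2R,3S)-7-(benzyloxy)-2-[4-(benzyloxy)-3-methoxyphenyl]-3-[(benzyloxy)methyl]-2,3-dihydro-1-benzofuran-4-carbaldehyde, via aryllithium 18 (not isolated)
Conditions: n-BuLi (1.1 equiv), THF, −78 °C; DMF, −78 to 0 °C; then H2O
Reagents that add atoms: N,N-dimethylformamide, CN(C)C=O
Why: Bromine–lithium exchange followed by Bouveault formylation with DMF, fast at −78 °C so that the benzyl ethers are not deprotonated.

Step 15
Reactants: 20 2',4',6'-trihydroxyacetophenone
Product: 21 1-[2,4-bis(benzyloxy)-6-hydroxyphenyl]ethan-1-one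
Conditions: BnBr (2.1 equiv), K2CO3, DMF, rt
Reagents that add atoms: benzyl bromide, BrCc1ccccc1
Why: Williamson etherification that stops after two benzyl groups, because the remaining ortho hydroxyl is hydrogen-bonded to the ketone and poorly nucleophilic.

Step 16
Reactants: 19 (2R,3S)-7-(benzyloxy)-2-[4-(benzyloxy)-3-methoxyphenyl]-3-[(benzyloxy)methyl]-2,3-dihydro-1-benzofuran-4-carbaldehyde; 21 1-[2,4-bis(benzyloxy)-6-hydroxyphenyl]ethan-1-one
Product: 22 (E)-1-[2,4-bis(benzyloxy)-6-hydroxyphenyl]-3-{(2R,3S)-7-(benzyloxy)-2-[4-(benzyloxy)-3-methoxyphenyl]-3-[(benzyloxy)methyl]-2,3-dihydro-1-benzofuran-4-yl}prop-2-en-1-one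
Conditions: KOH (50% aq.), EtOH/THF, rt
Reagents that add atoms: none
Why: Claisen–Schmidt condensation of the methyl ketone enolate with the non-enolisable aldehyde, with E1cB dehydration giving the E-enone; all hydroxyls except the chelated phenol are benzylated, so nothing else is base-sensitive.

Step 17
Reactants: 22 the (E)-chalcone
Product: 23 5,7-bis(benzyloxy)-2-{(2R,3S)-7-(benzyloxy)-2-[4-(benzyloxy)-3-methoxyphenyl]-3-[(benzyloxy)methyl]-2,3-dihydro-1-benzofuran-4-yl}-4H-chromen-4-one
Conditions: I2 (0.1 equiv), DMSO, 130 °C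
Reagents that add atoms: none
Why: Iodine-catalysed oxidative cyclisation of a 2'-hydroxychalcone to the flavone (oxa-Michael closure, iodination and loss of HI, with DMSO as terminal oxidant), which avoids the aurone formation expected from a direct Algar–Flynn–Oyamada reaction on a 6'-alkoxychalcone.

Step 18
Reactants: 23 the 5,7-bis(benzyloxy)flavone
Product: 25 5,7-bis(benzyloxy)-2-{(2R,3S)-7-(benzyloxy)-2-[4-(benzyloxy)-3-methoxyphenyl]-3-[(benzyloxy)methyl]-2,3-dihydro-1-benzofuran-4-yl}-3-hydroxy-4H-chromen-4-one, via epoxide 24 (not isolated)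
Conditions: dimethyldioxirane (acetone solution, excess), CH2Cl2, 0 °C; then p-TsOH·H2O (cat.), rt
Reagents that add atoms: dimethyldioxirane, CC1(C)OO1
Why: Dioxirane epoxidation of the enol-ether-like C2=C3 bond of the 5,7-dialkoxyflavone, then acid-catalysed opening and tautomerisation of the epoxide to the 3-hydroxyflavone, the established way to turn benzylated flavones into flavonols.

Step 19
Reactants: 25 the pentabenzyl flavonol
Product: 26 3,5,7-trihydroxy-2-[(2R,3S)-7-hydroxy-2-(4-hydroxy-3-methoxyphenyl)-3-(hydroxymethyl)-2,3-dihydro-1-benzofuran-4-yl]-4H-chromen-4-one (CNP0195987.1)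
Conditions: H2 (1 atm), 10% Pd/C, THF/MeOH, rt
Reagents that add atoms: none
Why: Catalytic hydrogenolysis of the five benzyl ethers, mild enough to leave the cyclic benzylic ether of the dihydrobenzofuran and the flavonol double bond untouched, so both stereocentres reach the target unchanged.

**Compound list**

1 | 2,3-dihydroxybenzaldehyde | O=Cc1cccc(O)c1O | starting material
2 | 3-(benzyloxy)-2-hydroxybenzaldehyde | O=Cc1cccc(OCc2ccccc2)c1O | intermediate
3 | 2-(benzyloxy)-6-formylphenyl acetate | CC(=O)Oc1c(C=O)cccc1OCc1ccccc1 | intermediate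
4 | 6-(benzyloxy)-3-bromo-2-formylphenyl acetate | CC(=O)Oc1c(C=O)c(Br)ccc1OCc1ccccc1 | intermediate
5 | 6-(benzyloxy)-3-bromo-2-(1-hydroxyethyl)phenol (racemic) | CC(O)c1c(Br)ccc(OCc2ccccc2)c1O | intermediate
6 | 1-[3-(benzyloxy)-6-bromo-2-hydroxyphenyl]ethan-1-one | CC(=O)c1c(Br)ccc(OCc2ccccc2)c1O | intermediate
7 | (E)-1-[3-(benzyloxy)-6-bromo-2-hydroxyphenyl]-3-(dimethylamino)prop-2-en-1-one (enaminone, not isolated) | CN(C)/C=C/C(=O)c1c(Br)ccc(OCc2ccccc2)c1O | intermediate
8 | 8-(benzyloxy)-5-bromo-4H-chromen-4-one | O=c1ccoc2c(OCc3ccccc3)ccc(Br)c12 | intermediate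
9 | 2-methoxy-4-(4,4,5,5-tetramethyl-1,3,2-dioxaborolan-2-yl)phenol | COc1cc(B2OC(C)(C)C(C)(C)O2)ccc1O | starting material
10 | 2-methoxy-4-(4,4,5,5-tetramethyl-1,3,2-dioxaborolan-2-yl)phenyl methanesulfonate | COc1cc(B2OC(C)(C)C(C)(C)O2)ccc1OS(C)(=O)=O | intermediate
11 | [3-methoxy-4-(methylsulfonyloxy)phenyl]boronic acid | COc1cc(B(O)O)ccc1OS(C)(=O)=O | intermediate
12 | (2R)-8-(benzyloxy)-5-bromo-2-[3-methoxy-4-(methylsulfonyloxy)phenyl]-2,3-dihydro-4H-chromen-4-one | COc1cc([C@@H]2Oc3c(OCc4ccccc4)ccc(Br)c3C(=O)C2)ccc1OS(C)(=O)=O | intermediate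
13 | (2R)-8-(benzyloxy)-5-bromo-4-methoxy-2-[3-methoxy-4-(methylsulfonyloxy)phenyl]-2H-chromene (enol ether, not isolated) | COc1cc([C@@H]2Oc3c(OCc4ccccc4)ccc(Br)c3C(OC)=C2)ccc1OS(C)(=O)=O | intermediate
14 | methyl (2R,3R)-7-(benzyloxy)-4-bromo-2-[3-methoxy-4-(methylsulfonyloxy)phenyl]-2,3-dihydro-1-benzofuran-3-carboxylate (trans) | COc1cc([C@@H]2Oc3c(OCc4ccccc4)ccc(Br)c3[C@H]2C(=O)OC)ccc1OS(C)(=O)=O | intermediate
15 | 4-[(2R,3S)-7-(benzyloxy)-4-bromo-3-(hydroxymethyl)-2,3-dihydro-1-benzofuran-2-yl]-2-methoxyphenyl methanesulfonate | COc1cc([C@@H]2Oc3c(OCc4ccccc4)ccc(Br)c3[C@H]2CO)ccc1OS(C)(=O)=O | intermediate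
16 | 4-[(2R,3S)-7-(benzyloxy)-4-bromo-3-(hydroxymethyl)-2,3-dihydro-1-benzofuran-2-yl]-2-methoxyphenol | COc1cc([C@@H]2Oc3c(OCc4ccccc4)ccc(Br)c3[C@H]2CO)ccc1O | intermediate
17 | (2R,3S)-7-(benzyloxy)-2-[4-(benzyloxy)-3-methoxyphenyl]-3-[(benzyloxy)methyl]-4-bromo-2,3-dihydro-1-benzofuran | COc1cc([C@@H]2Oc3c(OCc4ccccc4)ccc(Br)c3[C@H]2COCc2ccccc2)ccc1OCc1ccccc1 | intermediate
18 | 4-lithio derivative of 17 (aryllithium, not isolated) | COc1cc([C@@H]2Oc3c(OCc4ccccc4)ccc([Li])c3[C@H]2COCc2ccccc2)ccc1OCc1ccccc1 | intermediate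
19 | (2R,3S)-7-(benzyloxy)-2-[4-(benzyloxy)-3-methoxyphenyl]-3-[(benzyloxy)methyl]-2,3-dihydro-1-benzofuran-4-carbaldehyde | COc1cc([C@@H]2Oc3c(OCc4ccccc4)ccc(C=O)c3[C@H]2COCc2ccccc2)ccc1OCc1ccccc1 | intermediate
20 | 2',4',6'-trihydroxyacetophenone | CC(=O)c1c(O)cc(O)cc1O | starting material
21 | 1-[2,4-bis(benzyloxy)-6-hydroxyphenyl]ethan-1-one | CC(=O)c1c(O)cc(OCc2ccccc2)cc1OCc1ccccc1 | intermediate
22 | (E)-1-[2,4-bis(benzyloxy)-6-hydroxyphenyl]-3-{(2R,3S)-7-(benzyloxy)-2-[4-(benzyloxy)-3-methoxyphenyl]-3-[(benzyloxy)methyl]-2,3-dihydro-1-benzofuran-4-yl}prop-2-en-1-one | COc1cc([C@@H]2Oc3c(OCc4ccccc4)ccc(/C=C/C(=O)c4c(O)cc(OCc5ccccc5)cc4OCc4ccccc4)c3[C@H]2COCc2ccccc2)ccc1OCc1ccccc1 | intermediate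
23 | 5,7-bis(benzyloxy)-2-{(2R,3S)-7-(benzyloxy)-2-[4-(benzyloxy)-3-methoxyphenyl]-3-[(benzyloxy)methyl]-2,3-dihydro-1-benzofuran-4-yl}-4H-chromen-4-one | COc1cc([C@@H]2Oc3c(OCc4ccccc4)ccc(-c4cc(=O)c5c(OCc6ccccc6)cc(OCc6ccccc6)cc5o4)c3[C@H]2COCc2ccccc2)ccc1OCc1ccccc1 | intermediate
24 | 2,3-epoxide of flavone 23 (mixture of epoxide diastereomers, not isolated) | COc1cc([C@@H]2Oc3c(OCc4ccccc4)ccc(C45OC4C(=O)c4c(OCc6ccccc6)cc(OCc6ccccc6)cc4O5)c3[C@H]2COCc2ccccc2)ccc1OCc1ccccc1 | intermediate
25 | 5,7-bis(benzyloxy)-2-{(2R,3S)-7-(benzyloxy)-2-[4-(benzyloxy)-3-methoxyphenyl]-3-[(benzyloxy)methyl]-2,3-dihydro-1-benzofuran-4-yl}-3-hydroxy-4H-chromen-4-one | COc1cc([C@@H]2Oc3c(OCc4ccccc4)ccc(-c4oc5cc(OCc6ccccc6)cc(OCc6ccccc6)c5c(=O)c4O)c3[C@H]2COCc2ccccc2)ccc1OCc1ccccc1 | intermediate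
26 | 3,5,7-trihydroxy-2-[(2R,3S)-7-hydroxy-2-(4-hydroxy-3-methoxyphenyl)-3-(hydroxymethyl)-2,3-dihydro-1-benzofuran-4-yl]-4H-chromen-4-one | COc1cc([C@@H]2Oc3c(O)ccc(-c4oc5cc(O)cc(O)c5c(=O)c4O)c3[C@H]2CO)ccc1O | target

**Step count and risks**

Total step count: 19. Longest linear sequence: 16 (steps 1–6, 9–14, 16–19).

The three steps most likely to fail:

1. Step 10 (ring contraction). After the iodane has added at C3, loss of iodobenzene together with the C2 hydrogen (dehydrogenation to the flavone) or a shift of the C2 aryl group may outrun the shift of C4a. The peri bromine may also slow ketal and enol ether formation. Fallback: the same carbon is expelled by a Wolff rearrangement. Setting out from 12, LiN(SiMe3)2 in THF at −78 °C and CF3CO2CH2CF3 should give the 3-trifluoroacetyl flavanone F1; the low temperature keeps the enolate from opening to the chalcone. Detrifluoroacetylative diazo transfer (MsN3, Et3N, MeCN/H2O) should give the 3-diazoflavanone F2. Irradiation in MeOH should then trigger the Wolff rearrangement, in which C4a migrates to C3 and methanol adds to the ring-contracted ketene. This gives ester 14, possibly with its cis C3 epimer F3, which DBU in CH2Cl2 should equilibrate to the trans ester. The fallback comes back to the route at 14.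

2. Step 9 (asymmetric conjugate addition). Insertion of the hindered 5-bromo-8-benzyloxychromone may be slow, so that protodeboronation of 11 consumes the aryl donor. Reversible opening of the product to the chalcone would erode the enantiomeric purity. Fallback: racemic synthesis and kinetic resolution. Setting out from 6, condensation with 4-formyl-2-methoxyphenyl methanesulfonate F4 (from vanillin, MsCl, Et3N) and pyrrolidine in EtOH at 60 °C should give the racemic flavanone F5 by aldol condensation and oxa-Michael closure. Asymmetric transfer hydrogenation with RuCl(p-cymene)[(S,S)-TsDPEN] and HCO2H/Et3N, or with the antipodal catalyst (whichever reduces the (2S)-ketone faster), should convert the unwanted enantiomer into the cis-flavan-4-ol F6. The unreduced (R)-ketone is separated by chromatography, and the fallback comes back to the route at 12.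

3. Step 18 (C3 hydroxylation). Epoxidation of the flavone double bond is slow, and the dioxirane may instead oxidise benzylic C–H bonds (in particular C2–H of the dihydrobenzofuran) or the electron-rich rings. Fallback: anionic hydroxylation. Setting out from 23, LiN(i-Pr)2 in THF at −78 °C should deprotonate C3 of the flavone, and B(OMe)3 should trap the anion as the flavone 3-boronate F7. Oxidation of the carbon–boron bond with H2O2/AcOH should give the flavonol, and the fallback comes back to the route at 25.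

**Further compounds**

F1 | step 10 | (2R)-8-(benzyloxy)-5-bromo-2-[3-methoxy-4-(methylsulfonyloxy)phenyl]-3-(trifluoroacetyl)chroman-4-one | COc1cc([C@@H]2Oc3c(OCc4ccccc4)ccc(Br)c3C(=O)C2C(=O)C(F)(F)F)ccc1OS(C)(=O)=O
F2 | step 10 | (2S)-8-(benzyloxy)-5-bromo-3-diazo-2-[3-methoxy-4-(methylsulfonyloxy)phenyl]chroman-4-one (same arrangement at C2 as in 12; the descriptor changes by the priority rules) | COc1cc([C@@H]2Oc3c(OCc4ccccc4)ccc(Br)c3C(=O)C2=[N+]=[N-])ccc1OS(C)(=O)=O
F3 | step 10 | methyl (2R,3S)-7-(benzyloxy)-4-bromo-2-[3-methoxy-4-(methylsulfonyloxy)phenyl]-2,3-dihydro-1-benzofuran-3-carboxylate (cis) | COc1cc([C@@H]2Oc3c(OCc4ccccc4)ccc(Br)c3[C@@H]2C(=O)OC)ccc1OS(C)(=O)=O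
F4 | step 9 | 4-formyl-2-methoxyphenyl methanesulfonate | COc1cc(C=O)ccc1OS(C)(=O)=O
F5 | step 9 | racemic 8-(benzyloxy)-5-bromo-2-[3-methoxy-4-(methylsulfonyloxy)phenyl]chroman-4-one | COc1cc(C2Oc3c(OCc4ccccc4)ccc(Br)c3C(=O)C2)ccc1OS(C)(=O)=O
F6 | step 9 | 4-[(2S,4S)-8-(benzyloxy)-5-bromo-4-hydroxychroman-2-yl]-2-methoxyphenyl methanesulfonate (cis) | COc1cc([C@H]2Oc3c(OCc4ccccc4)ccc(Br)c3[C@@H](O)C2)ccc1OS(C)(=O)=O
F7 | step 18 | dimethyl {5,7-bis(benzyloxy)-2-[(2R,3S)-7-(benzyloxy)-2-(4-(benzyloxy)-3-methoxyphenyl)-3-((benzyloxy)methyl)-2,3-dihydro-1-benzofuran-4-yl]-4-oxo-4H-chromen-3-yl}boronate | COc1cc([C@@H]2Oc3c(OCc4ccccc4)ccc(-c4oc5cc(OCc6ccccc6)cc(OCc6ccccc6)c5c(=O)c4B(OC)OC)c3[C@H]2COCc2ccccc2)ccc1OCc1ccccc1
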